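**Retrosynthetic overview**

1. Target 24 ⇒ alcohol 23 (acetylation) ⇒ bicyclic enol ether 20, by exo-epoxidation and epoxide-to-allylic-alcohol isomerisation (sets C4, moves the enol ether to C2=C3).
2. 20 ⇒ cyclopentanone 18: the six-membered ring (bridge C2–C3–C4) is closed last by intramolecular allylic alkylation at C1 (C1–C2 bond, quaternary C1).
3. 18 ⇒ aldehyde 11 + methyl vinyl ether + allyl bromide; 11 ⇒ vinyl ketone 9 (ozonolysis).
4. 9 ⇒ allenyl cyclobutanol 8: key four-to-five ring expansion, a 1,2-shift of the benzylic ring carbon onto a palladium-bound methoxyallyl terminus, which builds the cyclopentanone and the quaternary C5–OMe centre.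
5. 8 ⇒ methoxyallene + cyclobutanone 5 ⇒ 3-methylcyclobutanone + 4-bromoveratrole (from catechol) by a desymmetrising α-arylation that sets C6, C7 and the absolute configuration. Ring order: four (bought) → five → six.

Atom labels C1–C8 in the comments are those of the target bicycle: C1 allyl bridgehead, C2=C3(OMe), C4 acetoxy carbon, C5 methoxy bridgehead, C6 aryl carbon, C7 methyl carbon, C8 ketone.

Assumption: the hand written for the chiral amine (step 3) and the Trost ligand (step 5) is the one taken to give the drawn enantiomer; the mirror-image reagent is used if the sense of induction proves opposite.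

**Route**

Step 1
Reactants: 1 catechol
Product: 2 veratrole (1,2-dimethoxybenzene)
Conditions: MeI (2.5 equiv), K2CO3, acetone, reflux
Reagents that add atoms: methyl iodide, CI
Why: Williamson ether synthesis methylates both phenols; no stereocentre is involved.

Step 2
Reactants: 2 veratrole
Product: 3 4-bromo-1,2-dimethoxybenzene
Conditions: NBS, MeCN, 0 to 23 °C
Reagents that add atoms: N-bromosuccinimide, O=C1CCC(=O)N1Br
Why: Electrophilic aromatic bromination goes para to one methoxy group, the only unhindered activated position.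

Step 3
Reactants: 3 4-bromo-1,2-dimethoxybenzene; 4 3-methylcyclobutan-1-one (2.5 equiv)
Product: 5 (2S,3S)-2-(3,4-dimethoxyphenyl)-3-methylcyclobutan-1-one
Conditions: Pd(OAc)2 (5 mol %), P(o-tol)3 (10 mol %), (S)-2-(diphenylmethyl)pyrrolidine (20 mol %), NaOAc (2 equiv), 1,4-dioxane, 70 °C
Reagents that add atoms: none
Why: Proposed new method: an enantioselective, desymmetrising intermolecular α-arylation by cooperative palladium/enamine catalysis, in which the chiral pyrrolidine forms the enamine at one of the two enantiotopic α-CH2 groups of 4 (this fixes C7), the enamine carbon attacks the arylpalladium bromide formed from 3 and zerovalent palladium on the face anti to the methyl group, and reductive elimination, iminium hydrolysis and equilibration of the acidic benzylic centre give the trans ketone (fixes C6); the closest known reactions are the racemic palladium/pyrrolidine α-arylation of cyclopentanones with aryl bromides and the intramolecular palladium/enamine desymmetrising α-arylation of 3-substituted cyclobutanones (Buchwald–Hartwig-type ketone α-arylation).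

Step 4
Reactants: 5 (2S,3S)-2-(3,4-dimethoxyphenyl)-3-methylcyclobutan-1-one; 6 methoxyallene
Product: 8 (1S,2S,3S)-2-(3,4-dimethoxyphenyl)-1-(1-methoxypropa-1,2-dien-1-yl)-3-methylcyclobutan-1-ol, via 1-lithio-1-methoxyallene 7 (not isolated)
Conditions: 6, n-BuLi, THF, −78 °C; LaCl3·2LiCl (10 mol %), 5, −78 °C; H2O
Reagents that add atoms: none
Why: 1,2-Addition of the α-lithiated alkoxyallene to the strained, very electrophilic cyclobutanone occurs anti to the neighbouring aryl group (the carbinol centre is destroyed in step 5).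

Step 5
Reactants: 8 (1S,2S,3S)-2-(3,4-dimethoxyphenyl)-1-(1-methoxypropa-1,2-dien-1-yl)-3-methylcyclobutan-1-ol
Product: 9 (2R,3S,4S)-3-(3,4-dimethoxyphenyl)-2-ethenyl-2-methoxy-4-methylcyclopentan-1-one
Conditions: Pd2(dba)3·CHCl3 (2.5 mol %), (R,R)-DACH-phenyl Trost ligand (7.5 mol %), PhCO2H (10 mol %), Et3N (10 mol %), ClCH2CH2Cl, 60 °C
Reagents that add atoms: none
Why: Key ring expansion by a palladium-catalysed Wagner–Meerwein (semipinacol-type) 1,2-shift: palladium hydride adds to the allene to give a 1-methoxyallyl unit on palladium, the electron-rich benzylic ring carbon (not the CH2) migrates with retention to the methoxy-bearing terminus anti to the metal, and ligand plus substrate bias place the vinyl group trans to the aryl group at the new quaternary C5.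

Step 6
Reactants: 9 (2R,3S,4S)-3-(3,4-dimethoxyphenyl)-2-ethenyl-2-methoxy-4-methylcyclopentan-1-one
Product: 11 (1S,2S,3S)-2-(3,4-dimethoxyphenyl)-1-methoxy-3-methyl-5-oxocyclopentane-1-carbaldehyde, via ozonide 10 (not isolated)
Conditions: O3, CH2Cl2, −78 °C (Sudan red 7B end point); PPh3, −78 to 23 °C
Reagents that add atoms: ozone, [O-][O+]=O
Why: Ozonolysis with reductive work-up cleaves the only alkene much faster than the dimethoxyarene is attacked and leaves the stereocentres untouched; the aldehyde is used crude.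

Step 7
Reactants: 11 (1S,2S,3S)-2-(3,4-dimethoxyphenyl)-1-methoxy-3-methyl-5-oxocyclopentane-1-carbaldehyde; 12 methyl vinyl ether
Product: 15 tert-butyl 1-[(1S,2S,3S)-2-(3,4-dimethoxyphenyl)-1-methoxy-3-methyl-5-oxocyclopentyl]-2-methoxyprop-2-en-1-yl carbonate (both epimers at the carbonate-bearing carbon), via 1-methoxyvinyllithium 13 (not isolated), via lithium alkoxide adduct 14 (not isolated)
Conditions: 12, t-BuLi, THF/pentane, −78 to 0 °C; 11, −78 °C; Boc2O, −78 to 0 °C
Reagents that add atoms: di-tert-butyl dicarbonate, CC(C)(C)OC(=O)OC(=O)OC(C)(C)C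
Why: The α-lithiated enol ether (acyl-anion equivalent) adds to the aldehyde in preference to the hindered ketone and the aldolate is trapped cold as the carbonate before retro-aldol cleavage; the new carbinol centre is a mixture that is erased in step 9.

Step 8
Reactants: 15 tert-butyl 1-[(1S,2S,3S)-2-(3,4-dimethoxyphenyl)-1-methoxy-3-methyl-5-oxocyclopentyl]-2-methoxyprop-2-en-1-yl carbonate; 16 allyl bromide
Product: 18 tert-butyl 1-[(1S,2S,3R)-2-(3,4-dimethoxyphenyl)-1-methoxy-3-methyl-5-oxo-4-(prop-2-en-1-yl)cyclopentyl]-2-methoxyprop-2-en-1-yl carbonate (epimer mixture at ring C4 and at the carbonate-bearing carbon), via lithium enolate 17 (not isolated)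
Conditions: LiN(SiMe3)2 (1.05 equiv), THF/DMPU, −78 °C; 16, −78 to −40 °C
Reagents that add atoms: none
Why: Kinetic enolate alkylation takes place at the only enolisable α-carbon (the other is quaternary); the configuration at C1 is irrelevant because it is re-enolised in step 9.

Step 9
Reactants: 18 tert-butyl 1-[(1S,2S,3R)-2-(3,4-dimethoxyphenyl)-1-methoxy-3-methyl-5-oxo-4-(prop-2-en-1-yl)cyclopentyl]-2-methoxyprop-2-en-1-yl carbonate
Product: 20 (1S,5R,6R,7S)-7-(3,4-dimethoxyphenyl)-1,3-dimethoxy-6-methyl-5-(prop-2-en-1-yl)bicyclo[3.2.1]oct-2-en-8-one, via lithium enolate 19 (not isolated)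
Conditions: LiN(SiMe3)2 (1.1 equiv), THF, −78 °C; Pd(PPh3)4 (5 mol %), −78 to 40 °C
Reagents that add atoms: none
Why: Intramolecular Tsuji–Trost allylic alkylation: zerovalent palladium ionises the allylic carbonate (both epimers converge by π–σ–π equilibration of the 2-methoxyallyl unit), the enolate attacks the unsubstituted allyl terminus, and because the tether can only bridge cis the quaternary C1 forms with the allyl group on the opposite face, aryl exo and methyl endo; O-allylation is reversible under the catalyst.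

Step 10
Reactants: 20 (1S,5R,6R,7S)-7-(3,4-dimethoxyphenyl)-1,3-dimethoxy-6-methyl-5-(prop-2-en-1-yl)bicyclo[3.2.1]oct-2-en-8-one
Product: 23 (1S,4S,5S,6S,7R)-6-(3,4-dimethoxyphenyl)-4-hydroxy-3,5-dimethoxy-7-methyl-1-(prop-2-en-1-yl)bicyclo[3.2.1]oct-2-en-8-one, via methoxy epoxide 21 (not isolated), via trimethylsilyl ether 22 (not isolated)
Conditions: dimethyldioxirane (1.05 equiv), acetone/CH2Cl2, −78 to −40 °C; Me3SiOTf, 2,6-lutidine, CH2Cl2, −78 °C; K2CO3 (cat.), MeOH, 0 °C
Reagents that add atoms: dimethyldioxirane, CC1(C)OO1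
Why: The electron-rich enol ether is epoxidised chemoselectively from the exo face (the side of the ketone bridge; the ethano bridge with its endo methyl shields the other side), and a Noyori-type silyl triflate/amine epoxide-to-allylic-ether isomerisation through the C3 oxocarbenium ion with loss of a C2 proton sets C4 and moves the enol ether to C2=C3.

Step 11
Reactants: 23 (1S,4S,5S,6S,7R)-6-(3,4-dimethoxyphenyl)-4-hydroxy-3,5-dimethoxy-7-methyl-1-(prop-2-en-1-yl)bicyclo[3.2.1]oct-2-en-8-one
Product: 24 (1S,4S,5S,6S,7R)-6-(3,4-dimethoxyphenyl)-3,5-dimethoxy-7-methyl-8-oxo-1-(prop-2-en-1-yl)bicyclo[3.2.1]oct-2-en-4-yl acetate (target CNP0221003.1)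
Conditions: Ac2O, pyridine, DMAP (cat.), CH2Cl2, 23 °C
Reagents that add atoms: acetic anhydride, CC(=O)OC(C)=O
Why: DMAP-catalysed O-acylation under basic conditions leaves the acid-sensitive enol ether and the C4 centre untouched.

**Compound list**

1 | catechol (benzene-1,2-diol) | Oc1ccccc1O | starting material
2 | veratrole (1,2-dimethoxybenzene) | COc1ccccc1OC | intermediate
3 | 4-bromo-1,2-dimethoxybenzene | COc1ccc(Br)cc1OC | intermediate
4 | 3-methylcyclobutan-1-one | CC1CC(=O)C1 | starting material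
5 | (2S,3S)-2-(3,4-dimethoxyphenyl)-3-methylcyclobutan-1-one (aryl and methyl trans) | O=C1[C@H](c2ccc(OC)c(OC)c2)[C@@H](C)C1 | intermediate
6 | methoxyallene (1-methoxypropa-1,2-diene) | COC=C=C | starting material
7 | 1-lithio-1-methoxyallene | [Li]C(OC)=C=C | intermediate (not isolated)
8 | (1S,2S,3S)-2-(3,4-dimethoxyphenyl)-1-(1-methoxypropa-1,2-dien-1-yl)-3-methylcyclobutan-1-ol (allenyl trans to aryl) | C=C=C(OC)[C@@]1(O)[C@H](c2ccc(OC)c(OC)c2)[C@@H](C)C1 | intermediate
9 | (2R,3S,4S)-3-(3,4-dimethoxyphenyl)-2-ethenyl-2-methoxy-4-methylcyclopentan-1-one (vinyl trans to aryl and cis to methyl) | C=C[C@](OC)(C1=O)[C@H](c2ccc(OC)c(OC)c2)[C@@H](C)C1 | intermediate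
10 | 3-[(1S,2S,3S)-2-(3,4-dimethoxyphenyl)-1-methoxy-3-methyl-5-oxocyclopentyl]-1,2,4-trioxolane (ozonide of 9) | O1COOC1[C@](OC)(C2=O)[C@H](c3ccc(OC)c(OC)c3)[C@@H](C)C2 | intermediate (not isolated)
11 | (1S,2S,3S)-2-(3,4-dimethoxyphenyl)-1-methoxy-3-methyl-5-oxocyclopentane-1-carbaldehyde | O=C[C@](OC)(C1=O)[C@H](c2ccc(OC)c(OC)c2)[C@@H](C)C1 | intermediate
12 | methyl vinyl ether (methoxyethene) | COC=C | starting material
13 | 1-methoxyvinyllithium | [Li]C(=C)OC | intermediate (not isolated)
14 | lithium 1-[(1S,2S,3S)-2-(3,4-dimethoxyphenyl)-1-methoxy-3-methyl-5-oxocyclopentyl]-2-methoxyprop-2-en-1-olate (both carbinol epimers) | C=C(OC)C(O[Li])[C@](OC)(C1=O)[C@H](c2ccc(OC)c(OC)c2)[C@@H](C)C1 | intermediate (not isolated)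
15 | tert-butyl 1-[(1S,2S,3S)-2-(3,4-dimethoxyphenyl)-1-methoxy-3-methyl-5-oxocyclopentyl]-2-methoxyprop-2-en-1-yl carbonate (both epimers at the carbonate-bearing carbon) | C=C(OC)C(OC(=O)OC(C)(C)C)[C@](OC)(C1=O)[C@H](c2ccc(OC)c(OC)c2)[C@@H](C)C1 | intermediate
16 | allyl bromide (3-bromoprop-1-ene) | C=CCBr | starting material
17 | lithium enolate of 15 (between the ketone carbon and the ring CH2) | C=C(OC)C(OC(=O)OC(C)(C)C)[C@]1(OC)C(O[Li])=C[C@H](C)[C@H]1c1ccc(OC)c(OC)c1 | intermediate (not isolated)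
18 | tert-butyl 1-[(1S,2S,3R)-2-(3,4-dimethoxyphenyl)-1-methoxy-3-methyl-5-oxo-4-(prop-2-en-1-yl)cyclopentyl]-2-methoxyprop-2-en-1-yl carbonate (epimers at ring C4 and at the carbonate-bearing carbon) | C=C(OC)C(OC(=O)OC(C)(C)C)[C@](OC)(C1=O)[C@H](c2ccc(OC)c(OC)c2)[C@@H](C)C1CC=C | intermediate
19 | lithium enolate of 18 (tetrasubstituted, allyl on the enolate carbon) | C=C(OC)C(OC(=O)OC(C)(C)C)[C@]1(OC)C(O[Li])=C(CC=C)[C@H](C)[C@H]1c1ccc(OC)c(OC)c1 | intermediate (not isolated)
20 | (1S,5R,6R,7S)-7-(3,4-dimethoxyphenyl)-1,3-dimethoxy-6-methyl-5-(prop-2-en-1-yl)bicyclo[3.2.1]oct-2-en-8-one (aryl exo, methyl endo) | C=CC[C@]12CC(OC)=C[C@](OC)(C1=O)[C@H](c1ccc(OC)c(OC)c1)[C@H]2C | intermediate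
21 | 2,3-epoxide of 20 (methoxy oxirane, oxygen on the face of the ketone bridge) | C=CC[C@]12C[C@]3(OC)O[C@@H]3[C@](OC)(C1=O)[C@H](c1ccc(OC)c(OC)c1)[C@H]2C | intermediate (not isolated)
22 | (1S,4S,5S,6S,7R)-6-(3,4-dimethoxyphenyl)-3,5-dimethoxy-7-methyl-1-(prop-2-en-1-yl)-4-[(trimethylsilyl)oxy]bicyclo[3.2.1]oct-2-en-8-one | C=CC[C@]12C=C(OC)[C@H](O[Si](C)(C)C)[C@](OC)(C1=O)[C@H](c1ccc(OC)c(OC)c1)[C@H]2C | intermediate (not isolated)
23 | (1S,4S,5S,6S,7R)-6-(3,4-dimethoxyphenyl)-4-hydroxy-3,5-dimethoxy-7-methyl-1-(prop-2-en-1-yl)bicyclo[3.2.1]oct-2-en-8-one | C=CC[C@]12C=C(OC)[C@H](O)[C@](OC)(C1=O)[C@H](c1ccc(OC)c(OC)c1)[C@H]2C | intermediate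
24 | (1S,4S,5S,6S,7R)-6-(3,4-dimethoxyphenyl)-3,5-dimethoxy-7-methyl-8-oxo-1-(prop-2-en-1-yl)bicyclo[3.2.1]oct-2-en-4-yl acetate | C=CC[C@]12C=C(OC)[C@H](OC(C)=O)[C@](OC)(C1=O)[C@H](c1ccc(OC)c(OC)c1)[C@H]2C | target

**Totals and risks**

Total step count: 11. Longest linear sequence: 11 steps (1 → 24).

The three steps most likely to fail are 3, 5 and 9.

Step 3, the proposed new arylation, may give low ee, diarylation or ring-opened products. The fallback uses known chemistry, sets out from 3 and comes back at 5. The lithium enolate (LiN(SiMe3)2) of N-acetyl-trans-2,5-dimethylpyrrolidine (enantiomer chosen for the configuration of 5) is α-arylated with 3 under Pd(dba)2/P(t-Bu)3 catalysis to give the arylacetamide 1-(trans-2,5-dimethylpyrrolidin-1-yl)-2-(3,4-dimethoxyphenyl)ethan-1-one F1. Tf2O and 2,6-di-tert-butylpyridine convert F1 into its keteniminium triflate, which adds propene in a Ghosez keteniminium–alkene cycloaddition under auxiliary control to give the cyclobutaniminium salt 1-[(2S,3S)-2-(3,4-dimethoxyphenyl)-3-methylcyclobutylidene]-trans-2,5-dimethylpyrrolidin-1-ium trifluoromethanesulfonate F2. Hydrolysis with aqueous NaHCO3, Et3N equilibration to the trans isomer and one recrystallisation give 5.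

Step 5 may suffer from migration of the CH2 carbon, from the wrong C5 epimer (vinyl cis to aryl) or from a mismatched ligand. The fallback sets out from 5 and comes back at 11; it replaces the palladium-bound allyl terminus by an epoxide trigger and makes the ozonolysis unnecessary. 1-Methoxyvinyllithium 13 adds to 5 to give (1S,2S,3S)-2-(3,4-dimethoxyphenyl)-1-(1-methoxyethenyl)-3-methylcyclobutan-1-ol F3. Dimethyldioxirane at −40 °C epoxidises the enol ether to (1S,2S,3S)-2-(3,4-dimethoxyphenyl)-1-(2-methoxyoxiran-2-yl)-3-methylcyclobutan-1-ol F4. Its oxocarbenium ion triggers the same benzylic 1,2-shift (epoxide-initiated semipinacol ring expansion, the bulkier CH2O group going trans to the aryl group) to give (2S,3S,4S)-3-(3,4-dimethoxyphenyl)-2-(hydroxymethyl)-2-methoxy-4-methylcyclopentan-1-one F5. Dess–Martin oxidation of F5 gives 11.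

Step 9 has to ionise a neopentyl-type carbonate and create a quaternary bridgehead; slow ionisation, O-allylation or carbonate transfer to the enolate are the risks. The fallback sets out from 18 and comes back at 20, through a Lewis-acid-generated cation instead of an allyl unit on palladium. KN(SiMe3)2 and Me3SiCl give the silyl enol ether tert-butyl 1-[(1S,2S,3R)-2-(3,4-dimethoxyphenyl)-1-methoxy-3-methyl-4-(prop-2-en-1-yl)-5-[(trimethylsilyl)oxy]cyclopent-4-en-1-yl]-2-methoxyprop-2-en-1-yl carbonate F6. Me3SiOTf (10 mol %) in CH2Cl2 at −78 °C ionises the allylic carbonate to the 2-methoxyallyl cation, which is captured at its free terminus by the silyl enol ether carbon (Reetz/Mukaiyama-type SN1 alkylation) to give 20.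

**Further compounds**

F1 | step 3 | 1-(trans-2,5-dimethylpyrrolidin-1-yl)-2-(3,4-dimethoxyphenyl)ethan-1-one (one enantiomer; auxiliary stereocentres left unspecified in the SMILES of F1 and F2) | CC1CCC(C)N1C(=O)Cc1ccc(OC)c(OC)c1
F2 | step 3 | 1-[(2S,3S)-2-(3,4-dimethoxyphenyl)-3-methylcyclobutylidene]-trans-2,5-dimethylpyrrolidin-1-ium trifluoromethanesulfonate | CC1CCC(C)[N+]1=C1[C@H](c2ccc(OC)c(OC)c2)[C@@H](C)C1.[O-]S(=O)(=O)C(F)(F)F
F3 | step 5 | (1S,2S,3S)-2-(3,4-dimethoxyphenyl)-1-(1-methoxyethenyl)-3-methylcyclobutan-1-ol | C=C(OC)[C@@]1(O)[C@H](c2ccc(OC)c(OC)c2)[C@@H](C)C1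
F4 | step 5 | (1S,2S,3S)-2-(3,4-dimethoxyphenyl)-1-(2-methoxyoxiran-2-yl)-3-methylcyclobutan-1-ol | COC1(CO1)[C@@]1(O)[C@H](c2ccc(OC)c(OC)c2)[C@@H](C)C1
F5 | step 5 | (2S,3S,4S)-3-(3,4-dimethoxyphenyl)-2-(hydroxymethyl)-2-methoxy-4-methylcyclopentan-1-one | OC[C@](OC)(C1=O)[C@H](c2ccc(OC)c(OC)c2)[C@@H](C)C1
F6 | step 9 | tert-butyl 1-[(1S,2S,3R)-2-(3,4-dimethoxyphenyl)-1-methoxy-3-methyl-4-(prop-2-en-1-yl)-5-[(trimethylsilyl)oxy]cyclopent-4-en-1-yl]-2-methoxyprop-2-en-1-yl carbonate | C=C(OC)C(OC(=O)OC(C)(C)C)[C@]1(OC)C(O[Si](C)(C)C)=C(CC=C)[C@H](C)[C@H]1c1ccc(OC)c(OC)c1
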